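**Retrosynthetic overview**

- The target, a (3R)-isoflavan, is reached by desilylation of its bis-silyl ether. That ether comes from an achiral isoflavone in one Ru-catalysed transfer-hydrogenation/deoxygenation cascade, which sets C3 by dynamic kinetic resolution.
- The isoflavone is cut across the pyran ring C (O1–C2–C3–C4–C4a–C8a) into a 2-fluoroaroyl chloride (ring A plus C4), the morpholine enamine of the ring-B arylacetaldehyde (C2–C3) and water (O1). This is a [3+3] annulation: C4–C3 forms by C-acylation and O1–C8a by SNAr.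
- Enabling feature: C4 is the benzylic carbon on C4a and lies ortho to the ether carbon C8a of ring A. As a ketone, C4 is an acyl electrophile, activates C8a–F (the C5 and C7 oxygens are meta to C8a) and acidifies C3–H. Later O1, the C5 methoxy and the C7 oxygen (ortho/para to C4) let the C4 oxygen leave.
- Ring order: ring A is bought and carboxylated by directed lithiation; the dimethylpyran ring on ring B is made by propargyl Claisen cyclisation; ring C is closed last, in the key step.

Key step: step 9

Assumption: the (R,R) antipode of the Ru catalyst is taken to give the (4R) carbinol, as with simple 4-chromanones; if the sense is opposite, the (S,S) antipode is used with no other change.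

**Route**

Step 1
Reactants: 1 3-fluoro-5-methoxyphenol; 2 chlorotriisopropylsilane
Product: 3 (3-fluoro-5-methoxyphenoxy)triisopropylsilane
Conditions: imidazole, DMF, rt
Reagents that add atoms: chlorotriisopropylsilane 2, CC(C)[Si](Cl)(C(C)C)C(C)C
Why: Imidazole-promoted silylation of a phenol, the bulky triisopropylsilyl ether being chosen because it does not coordinate alkyllithiums and shields both of its ortho positions.

Step 2
Reactants: 3 (3-fluoro-5-methoxyphenoxy)triisopropylsilane; 4 carbon dioxide
Product: 6 2-fluoro-6-methoxy-4-(triisopropylsilyloxy)benzoic acid, via aryllithium 5 (not isolated)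
Conditions: s-BuLi, THF, −78 °C; CO2 (g), −78 °C to rt; 1 M HCl, 0 °C
Reagents that add atoms: carbon dioxide 4, O=C=O
Why: Directed ortho-metalation removes the one proton flanked by fluorine (inductive acidification) and methoxy (lithium coordination) at a temperature where the ortho-fluoroaryllithium does not lose LiF, and carboxylation puts the future C4 carbon on the future C4a.

Step 3
Reactants: 6 2-fluoro-6-methoxy-4-(triisopropylsilyloxy)benzoic acid; 7 oxalyl chloride
Product: 8 2-fluoro-6-methoxy-4-(triisopropylsilyloxy)benzoyl chloride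
Conditions: (COCl)2, DMF (cat.), CH2Cl2, 0 °C to rt; evaporate, use crude
Reagents that add atoms: oxalyl chloride 7, O=C(Cl)C(=O)Cl
Why: Acid chloride formation through the catalytic chloroiminium (Vilsmeier-type) species under non-aqueous conditions that should leave the aryl silyl ether and the aryl fluoride untouched.

Step 4
Reactants: 9 2,4-dihydroxybenzaldehyde; 2 chlorotriisopropylsilane
Product: 10 2-hydroxy-4-(triisopropylsilyloxy)benzaldehyde
Conditions: imidazole, CH2Cl2, 0 °C
Reagents that add atoms: chlorotriisopropylsilane 2, CC(C)[Si](Cl)(C(C)C)C(C)C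
Why: Regioselective phenol silylation, since the 4-hydroxyl is the more acidic and unhindered one while the 2-hydroxyl is tied up in a hydrogen bond to the formyl group.

Step 5
Reactants: 10 2-hydroxy-4-(triisopropylsilyloxy)benzaldehyde; 11 3-chloro-3-methylbut-1-yne
Product: 12 2-(2-methylbut-3-yn-2-yloxy)-4-(triisopropylsilyloxy)benzaldehyde
Conditions: DBU, CuCl2 (cat.), MeCN, 0 °C to rt
Reagents that add atoms: 3-chloro-3-methylbut-1-yne 11, C#CC(C)(C)Cl
Why: Copper-catalysed propargylic etherification of a phenol with a tertiary propargylic chloride (ionisation assisted by the copper acetylide), run with an amidine base mild enough to keep the aryl silyl ether.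

Step 6
Reactants: 12 2-(2-methylbut-3-yn-2-yloxy)-4-(triisopropylsilyloxy)benzaldehyde
Product: 14 2,2-dimethyl-5-(triisopropylsilyloxy)-2H-chromene-8-carbaldehyde, via allenylphenol 13 (not isolated)
Conditions: PhNEt2, 170 °C
Reagents that add atoms: none
Why: Aromatic propargyl Claisen rearrangement to the allenylphenol followed by 1,5-hydrogen shift and 6π oxa-electrocyclisation, which can only use the single free ortho position between the two oxygens and so should give the ring-B chromene with the pyran oxygen next to the formyl-bearing carbon.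

Step 7
Reactants: 14 2,2-dimethyl-5-(triisopropylsilyloxy)-2H-chromene-8-carbaldehyde; 15 (methoxymethyl)triphenylphosphonium chloride
Product: 16 8-(2-methoxyethenyl)-2,2-dimethyl-5-(triisopropylsilyloxy)-2H-chromene (E/Z mixture)
Conditions: NaN(SiMe3)2, THF, 0 °C; then 14, 0 °C to rt
Reagents that add atoms: (methoxymethyl)triphenylphosphonium chloride 15, COC[P+](c1ccccc1)(c1ccccc1)c1ccccc1.[Cl-]
Why: Wittig methoxymethylenation of an aromatic aldehyde (one-carbon homologation) with a non-nucleophilic amide base that spares the silyl ether, the E/Z mixture being immaterial because both isomers hydrolyse to the same aldehyde.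

Step 8
Reactants: 16 8-(2-methoxyethenyl)-2,2-dimethyl-5-(triisopropylsilyloxy)-2H-chromene; 17 water; 18 morpholine
Product: 20 4-{(E)-2-[2,2-dimethyl-5-(triisopropylsilyloxy)-2H-chromen-8-yl]ethenyl}morpholine, via arylacetaldehyde 19 (not isolated)
Conditions: TsOH·H2O (cat.), THF/H2O, 40 °C; then morpholine (3 equiv), toluene, 4 Å MS, 50 °C (same flask after solvent exchange); used crude
Reagents that add atoms: morpholine 18, C1COCCN1
Why: Acid-catalysed enol ether hydrolysis gives the arylacetaldehyde, which is condensed at once with morpholine (Stork enamine formation with removal of water) to the conjugated and therefore favoured E enamine, so the condensation-prone aldehyde is never stored.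

Step 9
Reactants: 8 2-fluoro-6-methoxy-4-(triisopropylsilyloxy)benzoyl chloride; 20 4-{(E)-2-[2,2-dimethyl-5-(triisopropylsilyloxy)-2H-chromen-8-yl]ethenyl}morpholine; 17 water
Product: 23 3-[2,2-dimethyl-5-(triisopropylsilyloxy)-2H-chromen-8-yl]-5-methoxy-7-(triisopropylsilyloxy)-4H-chromen-4-one, via enaminone 21 (not isolated), via formyl ketone enol 22 (not isolated)
Conditions: Et3N, THF, 0 to 50 °C; then 1 M HCl (aq), rt; then NaHCO3 (excess), DMF added, 70 °C (one flask)
Reagents that add atoms: water 17, O
Why: The enamine β-carbon of 20 (the future C3) is acylated by aroyl chloride 8 (Stork enamine acylation, Et3N taking up HCl; any N-acylammonium formed first is itself an acyl donor, so the C-acyl vinylogous amide 21 is the thermodynamic sink), which forms C4–C3. Aqueous acid then exchanges the amine of 21 for oxygen to give the enolised α-formyl ketone 22, and its bicarbonate-generated enolate oxygen displaces fluoride from C8a by addition–elimination (SNAr through a Meisenheimer adduct), which forms O1–C8a and ends in the aromatic 4-pyranone. The closest known reaction type is the cycloacylation of enamines with 2-halobenzoyl chlorides used for 4-quinolones (Grohe–Heitzer type) together with the SNAr closure of 2-fluoroaryl 1,3-dicarbonyl enolates to chromones. Ring C closes in a 6-exo-trig sense at the fluorine-bearing arene carbon, the enolate being free to rotate into the required Z geometry, so that the E/Z isomers of 20, 21 and 22 all converge on one product. No stereocentre is created here (C3 stays trigonal until step 10). The selectivity needed is attack at C8a by oxygen only: it should be secured by the ortho C4 carbonyl, by the C5 and C7 oxygens standing meta to C8a (no mesomeric deactivation of the ipso carbon), by the tertiary nitrogen of 21 being unable to close a neutral ring, and by the mild bicarbonate base, which should spare the two aryl silyl ethers.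

Step 10
Reactants: 23 3-[2,2-dimethyl-5-(triisopropylsilyloxy)-2H-chromen-8-yl]-5-methoxy-7-(triisopropylsilyloxy)-4H-chromen-4-one
Product: 26 (3R)-3-[2,2-dimethyl-5-(triisopropylsilyloxy)-2H-chromen-8-yl]-5-methoxy-7-(triisopropylsilyloxy)chromane, via isoflavanone 24 (not isolated), via cis-isoflavan-4-ol 25 (not isolated)
Conditions: RuCl[(R,R)-TsDPEN](p-cymene) (5 mol %), HCO2H/Et3N (5:2), EtOAc, 50 °C
Reagents that add atoms: none
Why: Noyori-type asymmetric transfer hydrogenation run as a cascade, in which Ru–H adds conjugately to the 4-pyranone to give racemic isoflavanone 24 whose acidic C3–H epimerises through the enol faster than the ketone is reduced, the (R,R) catalyst reduces the (3R) ketone selectively to the cis (3R,4R) carbinol 25 (dynamic kinetic resolution, C4 set by the catalyst and C3 by hydride delivery anti to the aryl group), and the carbinol, whose C4 cation is stabilised by O1, the C5 methoxy and the C7 silyloxy group, ionises in the formic acid medium and takes up hydride to leave the C4 methylene with C3 fixed as (3R), the unactivated chromene double bond of ring B being inert to Ru–H.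

Step 11
Reactants: 26 (3R)-3-[2,2-dimethyl-5-(triisopropylsilyloxy)-2H-chromen-8-yl]-5-methoxy-7-(triisopropylsilyloxy)chromane
Product: 27 8-[(3R)-7-hydroxy-5-methoxy-3,4-dihydro-2H-chromen-3-yl]-2,2-dimethyl-2H-chromen-5-ol
Conditions: Bu4NF, AcOH (1:1), THF, 0 °C to rt
Reagents that add atoms: none
Why: Fluoride-induced cleavage of both aryl silyl ethers, buffered with acetic acid so that the phenoxides are protonated at once and neither the chromene double bond nor the C3 stereocentre (no acidic hydrogen and no ionisable neighbour left) is affected.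

**Compound list**

1 | 3-fluoro-5-methoxyphenol | COc1cc(O)cc(F)c1 | starting material
2 | chlorotriisopropylsilane | CC(C)[Si](Cl)(C(C)C)C(C)C | starting material
3 | (3-fluoro-5-methoxyphenoxy)triisopropylsilane | COc1cc(F)cc(O[Si](C(C)C)(C(C)C)C(C)C)c1 | intermediate
4 | carbon dioxide | O=C=O | starting material
5 | [2-fluoro-6-methoxy-4-(triisopropylsilyloxy)phenyl]lithium | [Li]c1c(F)cc(O[Si](C(C)C)(C(C)C)C(C)C)cc1OC | intermediate
6 | 2-fluoro-6-methoxy-4-(triisopropylsilyloxy)benzoic acid | COc1cc(O[Si](C(C)C)(C(C)C)C(C)C)cc(F)c1C(=O)O | intermediate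
7 | oxalyl chloride | O=C(Cl)C(=O)Cl | starting material
8 | 2-fluoro-6-methoxy-4-(triisopropylsilyloxy)benzoyl chloride | COc1cc(O[Si](C(C)C)(C(C)C)C(C)C)cc(F)c1C(=O)Cl | intermediate
9 | 2,4-dihydroxybenzaldehyde | O=Cc1ccc(O)cc1O | starting material
10 | 2-hydroxy-4-(triisopropylsilyloxy)benzaldehyde | O=Cc1ccc(O[Si](C(C)C)(C(C)C)C(C)C)cc1O | intermediate
11 | 3-chloro-3-methylbut-1-yne | C#CC(C)(C)Cl | starting material
12 | 2-(2-methylbut-3-yn-2-yloxy)-4-(triisopropylsilyloxy)benzaldehyde | C#CC(C)(C)Oc1cc(O[Si](C(C)C)(C(C)C)C(C)C)ccc1C=O | intermediate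
13 | 2-hydroxy-3-(3-methylbuta-1,2-dienyl)-4-(triisopropylsilyloxy)benzaldehyde | CC(C)=C=Cc1c(O)c(C=O)ccc1O[Si](C(C)C)(C(C)C)C(C)C | intermediate
14 | 2,2-dimethyl-5-(triisopropylsilyloxy)-2H-chromene-8-carbaldehyde | O=Cc1ccc(O[Si](C(C)C)(C(C)C)C(C)C)c2c1OC(C)(C)C=C2 | intermediate
15 | (methoxymethyl)triphenylphosphonium chloride | COC[P+](c1ccccc1)(c1ccccc1)c1ccccc1.[Cl-] | starting material
16 | 8-(2-methoxyethenyl)-2,2-dimethyl-5-(triisopropylsilyloxy)-2H-chromene (E/Z mixture) | COC=Cc1ccc(O[Si](C(C)C)(C(C)C)C(C)C)c2c1OC(C)(C)C=C2 | intermediate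
17 | water | O | starting material
18 | morpholine | C1COCCN1 | starting material
19 | 2-[2,2-dimethyl-5-(triisopropylsilyloxy)-2H-chromen-8-yl]acetaldehyde | O=CCc1ccc(O[Si](C(C)C)(C(C)C)C(C)C)c2c1OC(C)(C)C=C2 | intermediate
20 | 4-{(E)-2-[2,2-dimethyl-5-(triisopropylsilyloxy)-2H-chromen-8-yl]ethenyl}morpholine | O1CCN(CC1)/C=C/c1ccc(O[Si](C(C)C)(C(C)C)C(C)C)c2c1OC(C)(C)C=C2 | intermediate
21 | 2-[2,2-dimethyl-5-(triisopropylsilyloxy)-2H-chromen-8-yl]-1-[2-fluoro-6-methoxy-4-(triisopropylsilyloxy)phenyl]-3-(morpholin-4-yl)prop-2-en-1-one (E/Z mixture) | COc1cc(O[Si](C(C)C)(C(C)C)C(C)C)cc(F)c1C(=O)C(=CN1CCOCC1)c1ccc(O[Si](C(C)C)(C(C)C)C(C)C)c2c1OC(C)(C)C=C2 | intermediate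
22 | 2-[2,2-dimethyl-5-(triisopropylsilyloxy)-2H-chromen-8-yl]-1-[2-fluoro-6-methoxy-4-(triisopropylsilyloxy)phenyl]-3-hydroxyprop-2-en-1-one (enol of the α-formyl ketone) | COc1cc(O[Si](C(C)C)(C(C)C)C(C)C)cc(F)c1C(=O)C(=CO)c1ccc(O[Si](C(C)C)(C(C)C)C(C)C)c2c1OC(C)(C)C=C2 | intermediate
23 | 3-[2,2-dimethyl-5-(triisopropylsilyloxy)-2H-chromen-8-yl]-5-methoxy-7-(triisopropylsilyloxy)-4H-chromen-4-one | COc1cc(O[Si](C(C)C)(C(C)C)C(C)C)cc2occ(-c3ccc(O[Si](C(C)C)(C(C)C)C(C)C)c4c3OC(C)(C)C=C4)c(=O)c12 | intermediate
24 | racemic 3-[2,2-dimethyl-5-(triisopropylsilyloxy)-2H-chromen-8-yl]-5-methoxy-7-(triisopropylsilyloxy)chroman-4-one | COc1cc(O[Si](C(C)C)(C(C)C)C(C)C)cc2OCC(c3ccc(O[Si](C(C)C)(C(C)C)C(C)C)c4c3OC(C)(C)C=C4)C(=O)c12 | intermediate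
25 | (3R,4R)-3-[2,2-dimethyl-5-(triisopropylsilyloxy)-2H-chromen-8-yl]-5-methoxy-7-(triisopropylsilyloxy)chroman-4-ol (cis) | COc1cc(O[Si](C(C)C)(C(C)C)C(C)C)cc2c1[C@H](O)[C@H](c1ccc(O[Si](C(C)C)(C(C)C)C(C)C)c3c1OC(C)(C)C=C3)CO2 | intermediate
26 | (3R)-3-[2,2-dimethyl-5-(triisopropylsilyloxy)-2H-chromen-8-yl]-5-methoxy-7-(triisopropylsilyloxy)chromane | COc1cc(O[Si](C(C)C)(C(C)C)C(C)C)cc2c1C[C@H](c1ccc(O[Si](C(C)C)(C(C)C)C(C)C)c3c1OC(C)(C)C=C3)CO2 | intermediate
27 | 8-[(3R)-7-hydroxy-5-methoxy-3,4-dihydro-2H-chromen-3-yl]-2,2-dimethyl-2H-chromen-5-ol | COc1cc(O)cc2c1C[C@H](c1ccc(O)c3c1OC(C)(C)C=C3)CO2 | target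

**Summary**

Total step count: 11. Longest linear sequence: 8 steps (steps 4 to 8, then 9 to 11); steps 1 to 3 form the second branch.

**Steps most likely to fail**

Step 9. The acylation may stall at nitrogen or fail for steric reasons, since a di-ortho-substituted aroyl chloride meets a β-aryl enamine; the acid chloride would then be lost to hydrolysis in the aqueous stage. The fallback builds the ketone first and adds C2 afterwards. It sets out from aryllithium 5 (generated from 3 as in step 2) and aldehyde 19 (made from 16 by the first stage of step 8 and used at once). Compound 5 is transmetalated with CeCl3 and added to 19 at −78 °C to give the diarylethanol F1. Dess–Martin oxidation gives the 2-fluorodeoxybenzoin F2. Condensation with N,N-dimethylformamide dimethyl acetal (toluene, 90 °C) gives the dimethylamino enaminone F3. Hydrolysis and SNAr closure as in the later stages of step 9 (1 M HCl, then NaHCO3, DMF, 70 °C) returns to the route at 23.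

Step 10. Enantiomeric purity may erode because the well-stabilised C4 cation can lose and regain the C3 proton before hydride arrives, or the cascade may stop before deoxygenation. The fallback separates the three events and removes the oxygen without a cation. It sets out from 23. Conjugate reduction with LiBH(s-Bu)3 (THF, −78 °C) gives isoflavanone 24 as an isolated racemate. Transfer hydrogenation with the same Ru catalyst in a non-acidic medium (HCO2Na, H2O/EtOAc, Et3N 0.2 equiv, 30 °C) should stop at carbinol 25 by the same dynamic kinetic resolution. Treatment with NaH, CS2 and MeI gives the xanthate F4, and Barton–McCombie reduction (Bu3SnH, AIBN, toluene, 80 °C) returns to the route at 26. A thermal syn elimination of F4 towards C3 is not available, because the C3 hydrogen is anti to the C4 oxygen in the cis isomer.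

Step 8. The electron-rich arylacetaldehyde may self-condense or oxidise in the interval before it is trapped, and water removal may be incomplete. The fallback never liberates the aldehyde. It sets out from 16, which adds methanol under pyridinium tosylate catalysis (MeOH, rt) to give the dimethyl acetal F5, a storable aldehyde equivalent. Heating F5 with morpholine and a trace of TsOH, with distillation of methanol (toluene, 110 °C), converts it by acetal-to-enamine exchange and returns to the route at 20.

**Further compounds**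

F1 | step 9 | 2-[2,2-dimethyl-5-(triisopropylsilyloxy)-2H-chromen-8-yl]-1-[2-fluoro-6-methoxy-4-(triisopropylsilyloxy)phenyl]ethanol (racemic) | COc1cc(O[Si](C(C)C)(C(C)C)C(C)C)cc(F)c1C(O)Cc1ccc(O[Si](C(C)C)(C(C)C)C(C)C)c2c1OC(C)(C)C=C2
F2 | step 9 | 2-[2,2-dimethyl-5-(triisopropylsilyloxy)-2H-chromen-8-yl]-1-[2-fluoro-6-methoxy-4-(triisopropylsilyloxy)phenyl]ethanone | COc1cc(O[Si](C(C)C)(C(C)C)C(C)C)cc(F)c1C(=O)Cc1ccc(O[Si](C(C)C)(C(C)C)C(C)C)c2c1OC(C)(C)C=C2
F3 | step 9 | 3-(dimethylamino)-2-[2,2-dimethyl-5-(triisopropylsilyloxy)-2H-chromen-8-yl]-1-[2-fluoro-6-methoxy-4-(triisopropylsilyloxy)phenyl]prop-2-en-1-one | COc1cc(O[Si](C(C)C)(C(C)C)C(C)C)cc(F)c1C(=O)C(=CN(C)C)c1ccc(O[Si](C(C)C)(C(C)C)C(C)C)c2c1OC(C)(C)C=C2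
F4 | step 10 | O-{(3R,4R)-3-[2,2-dimethyl-5-(triisopropylsilyloxy)-2H-chromen-8-yl]-5-methoxy-7-(triisopropylsilyloxy)chroman-4-yl} S-methyl dithiocarbonate | COc1cc(O[Si](C(C)C)(C(C)C)C(C)C)cc2c1[C@H](OC(=S)SC)[C@H](c1ccc(O[Si](C(C)C)(C(C)C)C(C)C)c3c1OC(C)(C)C=C3)CO2
F5 | step 8 | 8-(2,2-dimethoxyethyl)-2,2-dimethyl-5-(triisopropylsilyloxy)-2H-chromene | COC(OC)Cc1ccc(O[Si](C(C)C)(C(C)C)C(C)C)c2c1OC(C)(C)C=C2
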